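**Retrosynthetic overview**

1. Last operations: acid removal of a catechol acetonide; before it, unmasking of the C3 formyl group from an exocyclic vinyl sulfide, with acid equilibration of C3.
2. Key disconnection: the C3–C4 bond of the 3,4-dihydro-2H-pyran (O1, C2–CH3, C3–CHO, C4–CH2CO2R, C5–CO2Me, C6), made by thiyl-radical addition to an alkyne and 6-exo-trig closure onto an acrylate. This is the only ring formed in the route; the arene is bought.
3. Enabling feature: C3 carries only an exocyclic formyl carbon (together a terminal alkyne at the hydration level), and the ring oxygen O1 is an enol ether oxygen held cis to C4 across C5=C6. O1–C6=C5 is therefore a rigid hinge that places alkyne carbon C3 and acrylate β-carbon C4 in a 1,7-enyne. With C3 sp2, the C2 methyl group alone steers C4.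
4. The enyne comes from three bought pieces: methyl coumalate (C6, C5–CO2Me, C4, CH2, C=O; its pyranone ring is opened by 1,6-addition of the alkoxide), (S)-but-3-yn-2-ol (O1, C2, CH3, C3, formyl carbon) and hydroxytyrosol (as acetonide, Mitsunobu), followed by Z to E isomerization of the acrylate.

Key step: step 4

Assumption: among the C3 epimers of the 2,4-trans aldehyde, the 3S isomer (formyl trans to the C4 arm) is taken to be the more stable one; step 5 relies on this.

**Route**

Step 1
Reactants: 1 hydroxytyrosol
Product: 2 2-(2,2-dimethyl-1,3-benzodioxol-5-yl)ethan-1-ol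
Conditions: 2,2-dimethoxypropane (3 equiv), TsOH·H2O (5 mol%), benzene, reflux (4 Å sieves); then 0.1 M HCl/THF, 0 °C, brief
Reagents that add atoms: 2,2-dimethoxypropane, COC(C)(C)OC
Why: Acid-catalysed transketalization (acetonide formation) ties up the two phenols, which would otherwise inhibit the radical chain of step 4 and compete as acidic partners in the Mitsunobu coupling of step 2, while the mixed ketal formed at the primary alcohol is cleaved again in the dilute-acid work-up.

Step 2
Reactants: 3 (2S)-but-3-yn-2-ol; 4 methyl coumalate; 2 2-(2,2-dimethyl-1,3-benzodioxol-5-yl)ethan-1-ol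
Product: 8 1-[2-(2,2-dimethyl-1,3-benzodioxol-5-yl)ethyl] 5-methyl (2Z,4E)-4-{[(2S)-but-3-yn-2-yloxy]methylidene}pent-2-enedioate, via sodium (2S)-but-3-yn-2-olate 5 (not isolated), via sodium (2Z)-dienoate carboxylate 6 (not isolated), via free (2Z)-dienoic acid 7 (not isolated)
Conditions: NaH (1.0 equiv), THF, 0 °C; 4, −78 → 0 °C; HCl (1.0 equiv, 4 M in dioxane), −78 °C; then 2, PPh3, DIAD, −78 → 0 °C
Reagents that add atoms: none
Why: Oxa-1,6-conjugate addition of alkoxide 5 to C6 of the 2-pyranone followed by electrocyclic ring opening (the established addition mode of methyl coumalate) unveils carboxylate 6, differentiated from the methyl ester and with the enol ether oxygen already cis to the acrylate arm, and Mitsunobu esterification then joins the liberated acid 7 to alcohol 2 by alkylation at oxygen without any acyl activation; the stereocentre of 3 is untouched because only its O–H bond reacts.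

Step 3
Reactants: 8 the (2Z,4E)-diester
Product: 9 1-[2-(2,2-dimethyl-1,3-benzodioxol-5-yl)ethyl] 5-methyl (2E,4E)-4-{[(2S)-but-3-yn-2-yloxy]methylidene}pent-2-enedioate
Conditions: I2 (5 mol%), CH2Cl2, visible light, rt; Na2S2O3 wash
Reagents that add atoms: none
Why: Iodine-atom-catalysed alkene isomerization (reversible addition of I• to the dienoate) should relax the (2Z)-acrylate to the thermodynamically preferred (2E)-isomer that the stereochemical model of step 4 needs, while the push–pull enol ether keeps its (4E) geometry.

Step 4
Reactants: 9 the (2E,4E)-diester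
Product: 12 methyl (2S,4R)-4-{2-[2-(2,2-dimethyl-1,3-benzodioxol-5-yl)ethoxy]-2-oxoethyl}-2-methyl-3-[(phenylsulfanyl)methylidene]-3,4-dihydro-2H-pyran-5-carboxylate (E/Z mixture at the exocyclic alkene; same spatial arrangement at C4 as 4S in the target), via β-phenylsulfanyl vinyl radical 10 (not isolated), via cyclized α-ester radical 11 (not isolated)
Conditions: PhSH (1.2 equiv, syringe pump over 8 h), Et3B (0.3 equiv), air, toluene (0.01 M), rt
Reagents that add atoms: thiophenol, Sc1ccccc1
Why: PhS• (from PhSH and Et3B/O2) adds reversibly to the terminal alkyne carbon, the resulting β-sulfanyl vinyl radical 10 (centred on C3) attacks C4, the β-carbon of the (E)-acrylate, and the α-ester radical 11 abstracts hydrogen from PhSH to carry the chain. The closest known reaction type is the thiol-mediated radical addition–cyclization of 1,n-enynes onto acrylates (thiol–yne addition followed by Giese-type ring closure). The dihydropyran is closed in the 6-exo-trig mode; the alternatives are a polarity-mismatched 7-endo attack at the acrylate α-carbon or a 5-endo attack on the enol ether. C4 is the only new stereocentre and is controlled by the C2 stereocentre through allylic 1,3-strain: C2–H eclipses the exocyclic C3=C bond and the C2 methyl group stands perpendicular to the vinyl plane, on the outside of the folding chain, while C3 attacks the planar s-trans dienoate from above, so the acrylate arm should end trans to the methyl group (2,4-trans), which is also the only arrangement with an equatorial methyl and a pseudoaxial C4 arm free of allylic strain against the C5 ester and the exocyclic alkene. The step needs ring closure to outrun hydrogen transfer to 10 and thiyl addition to stay on the alkyne; the cis enol ether O1–C6=C5 holds C3 and C4 within bonding distance, thiyl addition to the electron-poor alkenes is reversible, and the thiol is kept dilute by syringe pump. C3 is deliberately left sp2 (the vinyl sulfide is a masked formyl group), so that no 2,3-trans bias is built in during ring closure.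

Step 5
Reactants: 12 the vinyl sulfide
Product: 14 methyl (2S,3S,4S)-4-{2-[2-(2,2-dimethyl-1,3-benzodioxol-5-yl)ethoxy]-2-oxoethyl}-3-formyl-2-methyl-3,4-dihydro-2H-pyran-5-carboxylate, via 3R-epimeric aldehyde 13 (not isolated)
Conditions: HgCl2 (1.2 equiv), MeCN/H2O (4:1), 40 °C; then TsOH·H2O (10 mol%), CH2Cl2, rt
Reagents that add atoms: water, O
Why: Hydrolysis of the vinyl sulfide assisted by divalent mercury (protonation at C3, hydration of the thionium ion, loss of the thiolate to mercury) releases the formyl group, and acid-catalysed enolization should then funnel the C3 epimers into the 3S aldehyde, whose axial formyl group is anti to the pseudoaxial C4 arm and meets no syn-axial partner because the 1,3-related ring positions are O1 and the sp2 carbon C5.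

Step 6
Reactants: 14 the acetonide-protected aldehyde
Product: 15 methyl (2S,3S,4S)-4-{2-[2-(3,4-dihydroxyphenyl)ethoxy]-2-oxoethyl}-3-formyl-2-methyl-3,4-dihydro-2H-pyran-5-carboxylate (target)
Conditions: TFA/H2O (9:1), 0 °C → rt; evaporation
Reagents that add atoms: none
Why: Acid-catalysed ketal hydrolysis frees the catechol under conditions to which the vinylogous carbonate, both esters and the aldehyde should be stable, and the absence of base avoids retro-oxa-Michael opening of the C2–O1 bond and keeps C3 at its equilibrium configuration.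

**Compound list**

1 | hydroxytyrosol, 4-(2-hydroxyethyl)benzene-1,2-diol | OCCc1ccc(O)c(O)c1 | starting material
2 | 2-(2,2-dimethyl-1,3-benzodioxol-5-yl)ethan-1-ol | CC1(C)Oc2ccc(CCO)cc2O1 | intermediate
3 | (2S)-but-3-yn-2-ol | C[C@H](O)C#C | starting material
4 | methyl coumalate, methyl 2-oxo-2H-pyran-5-carboxylate | COC(=O)C1=COC(=O)C=C1 | starting material
5 | sodium (2S)-but-3-yn-2-olate | C[C@H]([O-])C#C.[Na+] | intermediate (not isolated)
6 | sodium (2Z,4E)-4-{[(2S)-but-3-yn-2-yloxy]methylidene}-5-methoxy-5-oxopent-2-enoate | [Na+].[O-]C(=O)/C=C\C(C(=O)OC)=C/O[C@@H](C)C#C | intermediate (not isolated)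
7 | (2Z,4E)-4-{[(2S)-but-3-yn-2-yloxy]methylidene}-5-methoxy-5-oxopent-2-enoic acid | OC(=O)/C=C\C(C(=O)OC)=C/O[C@@H](C)C#C | intermediate (not isolated)
8 | 1-[2-(2,2-dimethyl-1,3-benzodioxol-5-yl)ethyl] 5-methyl (2Z,4E)-4-{[(2S)-but-3-yn-2-yloxy]methylidene}pent-2-enedioate | CC1(C)Oc2ccc(CCOC(=O)/C=C\C(C(=O)OC)=C/O[C@@H](C)C#C)cc2O1 | intermediate
9 | 1-[2-(2,2-dimethyl-1,3-benzodioxol-5-yl)ethyl] 5-methyl (2E,4E)-4-{[(2S)-but-3-yn-2-yloxy]methylidene}pent-2-enedioate | CC1(C)Oc2ccc(CCOC(=O)/C=C/C(C(=O)OC)=C\O[C@@H](C)C#C)cc2O1 | intermediate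
10 | vinyl radical from addition of PhS• to the alkyne terminus of 9, radical centre on the carbon bonded to the (S)-CH(CH3)O carbon | CC1(C)Oc2ccc(CCOC(=O)/C=C/C(C(=O)OC)=C\O[C@@H](C)[C]=CSc3ccccc3)cc2O1 | intermediate (not isolated)
11 | (2S,4R)-configured cyclized radical, radical centre on the carbon α to the hydroxytyrosyl ester carbonyl | COC(=O)C1=CO[C@@H](C)C(=CSc2ccccc2)[C@@H]1[CH]C(=O)OCCc1ccc2OC(C)(C)Oc2c1 | intermediate (not isolated)
12 | methyl (2S,4R)-4-{2-[2-(2,2-dimethyl-1,3-benzodioxol-5-yl)ethoxy]-2-oxoethyl}-2-methyl-3-[(phenylsulfanyl)methylidene]-3,4-dihydro-2H-pyran-5-carboxylate (E/Z mixture) | COC(=O)C1=CO[C@@H](C)C(=CSc2ccccc2)[C@@H]1CC(=O)OCCc1ccc2OC(C)(C)Oc2c1 | intermediate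
13 | methyl (2S,3R,4S)-4-{2-[2-(2,2-dimethyl-1,3-benzodioxol-5-yl)ethoxy]-2-oxoethyl}-3-formyl-2-methyl-3,4-dihydro-2H-pyran-5-carboxylate | COC(=O)C1=CO[C@@H](C)[C@H](C=O)[C@@H]1CC(=O)OCCc1ccc2OC(C)(C)Oc2c1 | intermediate (not isolated)
14 | methyl (2S,3S,4S)-4-{2-[2-(2,2-dimethyl-1,3-benzodioxol-5-yl)ethoxy]-2-oxoethyl}-3-formyl-2-methyl-3,4-dihydro-2H-pyran-5-carboxylate | COC(=O)C1=CO[C@@H](C)[C@@H](C=O)[C@@H]1CC(=O)OCCc1ccc2OC(C)(C)Oc2c1 | intermediate
15 | methyl (2S,3S,4S)-4-{2-[2-(3,4-dihydroxyphenyl)ethoxy]-2-oxoethyl}-3-formyl-2-methyl-3,4-dihydro-2H-pyran-5-carboxylate | COC(=O)C1=CO[C@@H](C)[C@@H](C=O)[C@@H]1CC(=O)OCCc1ccc(O)c(O)c1 | target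

**Step count and risks**

Total steps: 6. Longest linear sequence: 6 steps (1 → 2 → 8 → 9 → 12 → 14 → 15); 5 steps from 3 or 4.

The steps most likely to fail are, in this order, step 4, step 5 and step 2.

In step 4, hydrogen transfer from the thiol to vinyl radical 10 may outrun ring closure, and the facial selectivity at C4 rests on substrate control by the remote C2 methyl group, which may prove low. The fallback replaces the radical chain by a catalyst-controlled acetoxypalladation-initiated enyne cyclization. It sets out from 9: Pd(OAc)2 (5 mol%) with a chiral bis(oxazoline) ligand in AcOH at 60 °C should add acetate and divalent palladium trans across the alkyne, insert the acrylate into the alkenyl–palladium bond and end by protonolysis. This would give the enol acetate methyl (2S,4S)-3-[(acetyloxy)methylidene]-4-{2-[2-(2,2-dimethyl-1,3-benzodioxol-5-yl)ethoxy]-2-oxoethyl}-2-methyl-3,4-dihydro-2H-pyran-5-carboxylate F1, with C4 under ligand control. Lipase-mediated alcoholysis of the enol ester (lipase B from Candida antarctica, n-butanol, toluene, rt) followed by the TsOH equilibration of step 5 comes back to the route at 14.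

In step 5, the vinyl sulfide is a vinylogous thioacetal of the C2–O1 bond, so the Lewis acid may ionize that bond, opening the ring and eroding the C2 configuration; convergence of the C3 epimers may also be slow. The fallback avoids the mercury salt and unmasks the aldehyde oxidatively. It sets out from 12: addition of thiophenol under Brønsted acid catalysis (PhSH, TsOH 5 mol%, CH2Cl2, 0 °C) traps the thionium ion as the S,S-acetal methyl (2S,4S)-3-[bis(phenylsulfanyl)methyl]-4-{2-[2-(2,2-dimethyl-1,3-benzodioxol-5-yl)ethoxy]-2-oxoethyl}-2-methyl-3,4-dihydro-2H-pyran-5-carboxylate F2 (C3 epimers). Oxidative hydrolysis with PhI(OCOCF3)2 in MeCN/H2O and the same TsOH equilibration comes back at 14.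

In step 2, the free (2Z)-acid 7 may close back to the pyranone with loss of the butynyl alcohol before it is esterified. The fallback never liberates the acid and forms the ester by SN2 alkylation instead. It sets out from 2, which is converted by an Appel reaction (PPh3, I2, imidazole, CH2Cl2) into the iodide 5-(2-iodoethyl)-2,2-dimethyl-1,3-benzodioxole F3. The sodium carboxylate 6, generated as in step 2 but not acidified, is alkylated with it in DMF at rt, and the route is rejoined at 8.

**Further compounds**

F1 | step 4 | methyl (2S,4S)-3-[(acetyloxy)methylidene]-4-{2-[2-(2,2-dimethyl-1,3-benzodioxol-5-yl)ethoxy]-2-oxoethyl}-2-methyl-3,4-dihydro-2H-pyran-5-carboxylate | COC(=O)C1=CO[C@@H](C)C(=COC(C)=O)[C@@H]1CC(=O)OCCc1ccc2OC(C)(C)Oc2c1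
F2 | step 5 | methyl (2S,4S)-3-[bis(phenylsulfanyl)methyl]-4-{2-[2-(2,2-dimethyl-1,3-benzodioxol-5-yl)ethoxy]-2-oxoethyl}-2-methyl-3,4-dihydro-2H-pyran-5-carboxylate (C3 epimers) | COC(=O)C1=CO[C@@H](C)C(C(Sc2ccccc2)Sc2ccccc2)[C@@H]1CC(=O)OCCc1ccc2OC(C)(C)Oc2c1
F3 | step 2 | 5-(2-iodoethyl)-2,2-dimethyl-1,3-benzodioxole | CC1(C)Oc2ccc(CCI)cc2O1
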